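The route hinges on the C4–C5 bond of ring A, which links quaternary C4 to C5 beside quaternary C10. Since the C3 oxygen and the C6 ketone are 1,4-related, C4 and C5 are both α-carbonyl (enolate) carbons, a like-polarity pair that is joined by oxidising two enol ethers. That single step closes ring A, forms the crowded bond, sets C5 and delivers the 3,6-dioxo-7-ene. Its precursor is one ring B piece carrying C9 (CH2OSi) and quaternary C10: a kinetic C5=C6 silyl dienol ether whose side chain ends in a tetrasubstituted C3=C4 silyl enol ether, installed regiospecifically by 1,4-hydrosilylation of an isopropenyl ketone rather than by enolisation.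

Key step: step 11

Remark 1: positions are named in terpenoid numbering (C3 carbinol, C4 CMe2, C5 and C10 ring fusion, C6 ketone, C7=C8, C9 bearing C11); ring A is C1–C5 plus C10, ring B is C5–C10.
Remark 2: step 2 is not expected to distinguish the two C9 epimers, so the epimer with C11 cis to the C10 methyl is separated and the other is equilibrated and recycled.
Remark 3: in step 5 a lipase that acetylates the (4R,5S)-alcohol faster is chosen by trial; if the most selective one in the screen preferred the other enantiomer, the acetate would be collected and methanolysed (K2CO3, MeOH) to the same compound 8.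

Step 1
Reactants: 1 geranic acid
Product: 2 (3E/3Z)-4,8-dimethylnona-3,7-dien-2-one
Conditions: MeLi (2.2 equiv), Et2O, 0 °C; inverse quench into cold aq. NH4Cl
Reagents that add atoms: methyllithium, [Li]C
Why: Addition of the organolithium to the lithium carboxylate stops at the gem-diolate, which gives the methyl ketone only on work-up (ketone synthesis from a carboxylic acid and an organolithium); the alkene geometry does not matter because C10 becomes sp3 in step 2.

Step 2
Reactants: 2 (3E/3Z)-4,8-dimethylnona-3,7-dien-2-one; 3 methyl acetoacetate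
Product: 5 rac-methyl (1S,6R)-2,6-dimethyl-6-(4-methylpent-3-en-1-yl)-4-oxocyclohex-2-ene-1-carboxylate, via Michael adduct 4 (not isolated)
Conditions: ZnCl2 (0.3 equiv), toluene, reflux, Dean–Stark; chromatography of the C9 epimers; unwanted epimer recycled with NaOMe, MeOH
Reagents that add atoms: none
Why: Lewis-acid-mediated Michael addition of the β-keto ester to the β,β-disubstituted enone, then aldol condensation of the methyl ketone onto the activated keto group (Michael–aldol annulation of the isophorone-carboxylate type), builds ring B with quaternary C10 and the C6 enone; C9 stays epimerisable, so the epimer with C11 cis to the C10 methyl is taken and the other is returned to the equilibrium.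

Step 3
Reactants: 5 rac-methyl (1S,6R)-2,6-dimethyl-6-(4-methylpent-3-en-1-yl)-4-oxocyclohex-2-ene-1-carboxylate
Product: 6 rac-(4S,5R)-4-(hydroxymethyl)-3,5-dimethyl-5-(4-methylpent-3-en-1-yl)cyclohex-2-en-1-ol (both C6 carbinol epimers)
Conditions: LiAlH4, Et2O, −20 → 0 °C
Reagents that add atoms: none
Why: Hydride reduction of the ester to the C11 carbinol freezes the C9 configuration, and the β,β-disubstituted enone is reduced by 1,2-addition; the C6 carbinol centre is removed again in step 4.

Step 4
Reactants: 6 rac-(4S,5R)-4-(hydroxymethyl)-3,5-dimethyl-5-(4-methylpent-3-en-1-yl)cyclohex-2-en-1-ol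
Product: 7 rac-(4S,5R)-4-(hydroxymethyl)-3,5-dimethyl-5-(4-methylpent-3-en-1-yl)cyclohex-2-en-1-one
Conditions: MnO2 (activated), CH2Cl2, 23 °C
Reagents that add atoms: none
Why: Chemoselective allylic oxidation with MnO2 restores the C6 enone and leaves the saturated primary C11 alcohol free for the resolution.

Step 5
Reactants: 7 rac-(4S,5R)-4-(hydroxymethyl)-3,5-dimethyl-5-(4-methylpent-3-en-1-yl)cyclohex-2-en-1-one
Product: 8 (4S,5R)-4-(hydroxymethyl)-3,5-dimethyl-5-(4-methylpent-3-en-1-yl)cyclohex-2-en-1-one
Conditions: lipase (one that leaves 8 unreacted, taken from a screening panel), vinyl acetate, t-BuOMe, 30 °C, run just past half conversion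
Reagents that add atoms: none
Why: Lipase-catalysed irreversible transesterification (kinetic resolution) of a β-branched primary alcohol, a method used for 2-substituted cyclohexenylmethanols, should leave the (4S,5R)-alcohol and thereby fixes the absolute configuration at C9 and C10.

Step 6
Reactants: 8 (4S,5R)-4-(hydroxymethyl)-3,5-dimethyl-5-(4-methylpent-3-en-1-yl)cyclohex-2-en-1-one
Product: 9 (4S,5R)-4-{[tert-butyl(diphenyl)silyl]oxymethyl}-3,5-dimethyl-5-(4-methylpent-3-en-1-yl)cyclohex-2-en-1-one
Conditions: t-BuPh2SiCl, imidazole, DMF, 23 °C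
Reagents that add atoms: tert-butyl(chloro)diphenylsilane, CC(C)(C)[Si](Cl)(c1ccccc1)c1ccccc1
Why: Standard silylation of the primary alcohol gives an ether that survives ozone, Grignard reagent, amide base, tetravalent cerium and borohydride.

Step 7
Reactants: 9 (4S,5R)-4-{[tert-butyl(diphenyl)silyl]oxymethyl}-3,5-dimethyl-5-(4-methylpent-3-en-1-yl)cyclohex-2-en-1-one
Product: 11 3-[(1R,2S)-2-{[tert-butyl(diphenyl)silyl]oxymethyl}-1,3-dimethyl-5-oxocyclohex-3-en-1-yl]propanal, via secondary ozonide 10 (not isolated)
Conditions: O3, CH2Cl2, −78 °C, stopped at the indicator-dye end point; then PPh3, −78 → 23 °C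
Reagents that add atoms: ozone, [O-][O+]=O
Why: Ozonolysis with reductive work-up cleaves the electron-rich trisubstituted side-chain alkene much faster than the electron-poor enone double bond and exposes C3 as an aldehyde.

Step 8
Reactants: 11 3-[(1R,2S)-2-{[tert-butyl(diphenyl)silyl]oxymethyl}-1,3-dimethyl-5-oxocyclohex-3-en-1-yl]propanal
Product: 12 (4S,5R)-4-{[tert-butyl(diphenyl)silyl]oxymethyl}-5-(3-hydroxy-4-methylpent-4-en-1-yl)-3,5-dimethylcyclohex-2-en-1-one (both C3 carbinol epimers)
Conditions: CH2=C(CH3)MgBr (1.2 equiv), THF, −78 °C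
Reagents that add atoms: isopropenylmagnesium bromide, C=C(C)[Mg]Br
Why: Grignard 1,2-addition to the aldehyde is far faster at −78 °C than attack on the hindered β,β-disubstituted enone, and the new carbinol centre is erased in step 9.

Step 9
Reactants: 12 (4S,5R)-4-{[tert-butyl(diphenyl)silyl]oxymethyl}-5-(3-hydroxy-4-methylpent-4-en-1-yl)-3,5-dimethylcyclohex-2-en-1-one
Product: 13 (4S,5R)-4-{[tert-butyl(diphenyl)silyl]oxymethyl}-3,5-dimethyl-5-(4-methyl-3-oxopent-4-en-1-yl)cyclohex-2-en-1-one
Conditions: Dess–Martin periodinane, NaHCO3, CH2Cl2, 0 → 23 °C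
Reagents that add atoms: none
Why: Dess–Martin oxidation of the allylic alcohol gives the isopropenyl ketone under buffered, non-enolising conditions that spare the silyl ether and the ring enone.

Step 10
Reactants: 13 (4S,5R)-4-{[tert-butyl(diphenyl)silyl]oxymethyl}-3,5-dimethyl-5-(4-methyl-3-oxopent-4-en-1-yl)cyclohex-2-en-1-one
Product: 15 tert-butyl({(1R,6S)-2,6-dimethyl-6-[4-methyl-3-(triethylsilyloxy)pent-3-en-1-yl]-4-(trimethylsilyloxy)cyclohexa-2,4-dien-1-yl}methoxy)diphenylsilane, via chain triethylsilyl enol ether 14 (not isolated)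
Conditions: RhCl(PPh3)3 (1 mol %), Et3SiH (1.1 equiv), THF, 50 °C; then Me3SiCl, LiN(i-Pr)2 (1.3 equiv), −78 → 0 °C; cold NaHCO3/pentane work-up, used crude
Reagents that add atoms: triethylsilane, CC[SiH](CC)CC; chlorotrimethylsilane, C[Si](C)(C)Cl
Why: Rhodium-catalysed 1,4-hydrosilylation of the unhindered isopropenyl ketone can only give the tetrasubstituted C3=C4 enol ether and leaves the β,β-disubstituted ring enone, which is then deprotonated kinetically at C5 and trapped as the cross-conjugated dienol ether (kinetic enolate silylation); masking C3 first also prevents enolisation toward C2 and aldol attack of the ring enolate on the C3 ketone.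

Step 11
Reactants: 15 tert-butyl({(1R,6S)-2,6-dimethyl-6-[4-methyl-3-(triethylsilyloxy)pent-3-en-1-yl]-4-(trimethylsilyloxy)cyclohexa-2,4-dien-1-yl}methoxy)diphenylsilane
Product: 17 (4R,4aS,8aS)-4-{[tert-butyl(diphenyl)silyl]oxymethyl}-3,4a,8,8-tetramethyl-4a,5,6,8a-tetrahydronaphthalene-1,7(4H,8H)-dione, via cis-fused C5 epimer 16 (not isolated)
Conditions: (NH4)2Ce(NO3)6 (2.2 equiv), NaHCO3, MeCN, −30 → 0 °C; then K2CO3, MeOH, 23 °C
Reagents that add atoms: none
Why: Tetravalent cerium oxidises the more electron-rich trimethylsilyl dienol ether to a radical cation that loses silicon to give the cross-conjugated α-keto radical at C5, which adds to C4 of the triethylsilyl enol ether; the α-silyloxy radical at C3 is oxidised again and desilylated to the C3 ketone, and the reverse order of oxidation leads to the same bond. The closest known reaction type is the oxidative intramolecular coupling of two silyl enol ethers to a 1,4-diketone with (NH4)2Ce(NO3)6. Ring A closes by a 6-endo-trig radical addition (6-exo-trig if the C4 radical attacks the dienol ether), polarity-matched in either sense because an electrophilic α-keto radical meets an electron-rich enol ether carbon. The new stereocentre C5 is α to the C6 ketone and is set under thermodynamic control by the K2CO3 treatment, which should convert the cis-fused epimer into the trans-fused decalin with H5 anti to the C10 methyl. The step needs site selectivity for the C4–C5 union, which is secured because both enol ethers are regiodefined before oxidation (hydrosilylation for C3=C4, kinetic deprotonation for C5=C6) and only this union gives a six-membered ring. A radical bond formation also tolerates the crowding between quaternary C4 and C5 next to quaternary C10 that defeats enolate alkylation.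

Step 12
Reactants: 17 (4R,4aS,8aS)-4-{[tert-butyl(diphenyl)silyl]oxymethyl}-3,4a,8,8-tetramethyl-4a,5,6,8a-tetrahydronaphthalene-1,7(4H,8H)-dione
Product: 18 (1S,4R,4aS,7S,8aS)-4-{[tert-butyl(diphenyl)silyl]oxymethyl}-3,4a,8,8-tetramethyl-1,4,4a,5,6,7,8,8a-octahydronaphthalene-1,7-diol
Conditions: LiBH(s-Bu)3 (3 equiv), THF, −78 → 0 °C; then NaOH, H2O2
Reagents that add atoms: none
Why: The bulky trialkylborohydride attacks the C3 ketone along the equatorial direction and so gives the axial C3 alcohol of the target (diastereoselective ketone reduction), and it reduces the β,β-disubstituted C6 enone by 1,2-addition from the face away from the axial C4 and C10 methyls; that C6 carbinol is re-oxidised in step 15, so its configuration is immaterial.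

Step 13
Reactants: 18 (1S,4R,4aS,7S,8aS)-4-{[tert-butyl(diphenyl)silyl]oxymethyl}-3,4a,8,8-tetramethyl-1,4,4a,5,6,7,8,8a-octahydronaphthalene-1,7-diol
Product: 19 (1S,4R,4aS,7S,8aS)-4-(hydroxymethyl)-3,4a,8,8-tetramethyl-1,4,4a,5,6,7,8,8a-octahydronaphthalene-1,7-diol
Conditions: Bu4NF, THF, 23 °C
Reagents that add atoms: none
Why: Fluoride-induced desilylation frees the primary C11 alcohol at a stage where no enone is present, so no base-sensitive γ-proton is at risk.

Step 14
Reactants: 19 (1S,4R,4aS,7S,8aS)-4-(hydroxymethyl)-3,4a,8,8-tetramethyl-1,4,4a,5,6,7,8,8a-octahydronaphthalene-1,7-diol; 20 umbelliferone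
Product: 21 7-{[(1R,4S,4aS,6S,8aS)-4,6-dihydroxy-2,5,5,8a-tetramethyl-1,4,4a,5,6,7,8,8a-octahydronaphthalen-1-yl]methoxy}-2H-chromen-2-one
Conditions: PPh3, i-PrO2CN=NCO2i-Pr, THF, 0 → 23 °C
Reagents that add atoms: none
Why: Mitsunobu etherification with the acidic phenol engages only the primary C11 alcohol, because the axial C3 carbinol next to CMe2 and the hindered C6 carbinol are activated far more slowly; running it before re-oxidation avoids vinylogous elimination of the activated C11 oxygen across a C6 enone.

Step 15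
Reactants: 21 7-{[(1R,4S,4aS,6S,8aS)-4,6-dihydroxy-2,5,5,8a-tetramethyl-1,4,4a,5,6,7,8,8a-octahydronaphthalen-1-yl]methoxy}-2H-chromen-2-one
Product: 22 ferocaulidin
Conditions: MnO2 (activated), CH2Cl2, 23 °C
Reagents that add atoms: none
Why: Neutral allylic oxidation with MnO2 returns the C6 enone without touching the saturated C3 carbinol, the coumarin or the base-sensitive C9–H.

Compound list
1 | geranic acid, (2E/2Z)-3,7-dimethylocta-2,6-dienoic acid (commercial isomer mixture) | CC(C)=CCCC(C)=CC(=O)O | starting material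
2 | (3E/3Z)-4,8-dimethylnona-3,7-dien-2-one | CC(C)=CCCC(C)=CC(C)=O | intermediate
3 | methyl acetoacetate | CC(=O)CC(=O)OC | starting material
4 | methyl 2-acetyl-3,7-dimethyl-3-(2-oxopropyl)oct-6-enoate (Michael adduct; stereoisomer mixture; not isolated) | CC(=O)CC(C)(CCC=C(C)C)C(C(C)=O)C(=O)OC | intermediate
5 | rac-methyl (1S,6R)-2,6-dimethyl-6-(4-methylpent-3-en-1-yl)-4-oxocyclohex-2-ene-1-carboxylate (racemate; ester cis to the methyl on the quaternary carbon; drawn enantiomer is the one carried on) | CC1=CC(=O)C[C@@](C)(CCC=C(C)C)[C@@H]1C(=O)OC | intermediate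
6 | rac-(4S,5R)-4-(hydroxymethyl)-3,5-dimethyl-5-(4-methylpent-3-en-1-yl)cyclohex-2-en-1-ol (racemate; both carbinol epimers at ring C1) | CC1=CC(O)C[C@@](C)(CCC=C(C)C)[C@@H]1CO | intermediate
7 | rac-(4S,5R)-4-(hydroxymethyl)-3,5-dimethyl-5-(4-methylpent-3-en-1-yl)cyclohex-2-en-1-one (racemate; relative configuration as drawn) | CC1=CC(=O)C[C@@](C)(CCC=C(C)C)[C@@H]1CO | intermediate
8 | (4S,5R)-4-(hydroxymethyl)-3,5-dimethyl-5-(4-methylpent-3-en-1-yl)cyclohex-2-en-1-one (single enantiomer) | CC1=CC(=O)C[C@@](C)(CCC=C(C)C)[C@@H]1CO | intermediate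
9 | (4S,5R)-4-{[tert-butyl(diphenyl)silyl]oxymethyl}-3,5-dimethyl-5-(4-methylpent-3-en-1-yl)cyclohex-2-en-1-one | CC1=CC(=O)C[C@@](C)(CCC=C(C)C)[C@@H]1CO[Si](c1ccccc1)(c1ccccc1)C(C)(C)C | intermediate
10 | (4S,5R)-4-{[tert-butyl(diphenyl)silyl]oxymethyl}-5-[2-(5,5-dimethyl-1,2,4-trioxolan-3-yl)ethyl]-3,5-dimethylcyclohex-2-en-1-one (secondary ozonide; not isolated) | CC1=CC(=O)C[C@@](C)(CCC2OOC(C)(C)O2)[C@@H]1CO[Si](c1ccccc1)(c1ccccc1)C(C)(C)C | intermediate
11 | 3-[(1R,2S)-2-{[tert-butyl(diphenyl)silyl]oxymethyl}-1,3-dimethyl-5-oxocyclohex-3-en-1-yl]propanal | CC1=CC(=O)C[C@@](C)(CCC=O)[C@@H]1CO[Si](c1ccccc1)(c1ccccc1)C(C)(C)C | intermediate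
12 | (4S,5R)-4-{[tert-butyl(diphenyl)silyl]oxymethyl}-5-(3-hydroxy-4-methylpent-4-en-1-yl)-3,5-dimethylcyclohex-2-en-1-one (both side-chain carbinol epimers) | CC1=CC(=O)C[C@@](C)(CCC(O)C(C)=C)[C@@H]1CO[Si](c1ccccc1)(c1ccccc1)C(C)(C)C | intermediate
13 | (4S,5R)-4-{[tert-butyl(diphenyl)silyl]oxymethyl}-3,5-dimethyl-5-(4-methyl-3-oxopent-4-en-1-yl)cyclohex-2-en-1-one | CC1=CC(=O)C[C@@](C)(CCC(=O)C(C)=C)[C@@H]1CO[Si](c1ccccc1)(c1ccccc1)C(C)(C)C | intermediate
14 | (4S,5R)-4-{[tert-butyl(diphenyl)silyl]oxymethyl}-3,5-dimethyl-5-[4-methyl-3-(triethylsilyloxy)pent-3-en-1-yl]cyclohex-2-en-1-one (not isolated) | CC1=CC(=O)C[C@@](C)(CCC(O[Si](CC)(CC)CC)=C(C)C)[C@@H]1CO[Si](c1ccccc1)(c1ccccc1)C(C)(C)C | intermediate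
15 | tert-butyl({(1R,6S)-2,6-dimethyl-6-[4-methyl-3-(triethylsilyloxy)pent-3-en-1-yl]-4-(trimethylsilyloxy)cyclohexa-2,4-dien-1-yl}methoxy)diphenylsilane (key-step precursor; C11 cis to the C10 methyl) | CC1=CC(O[Si](C)(C)C)=C[C@@](C)(CCC(O[Si](CC)(CC)CC)=C(C)C)[C@@H]1CO[Si](c1ccccc1)(c1ccccc1)C(C)(C)C | intermediate
16 | (4R,4aS,8aR)-4-{[tert-butyl(diphenyl)silyl]oxymethyl}-3,4a,8,8-tetramethyl-4a,5,6,8a-tetrahydronaphthalene-1,7(4H,8H)-dione (cis-fused C5 epimer; not isolated) | CC1=CC(=O)[C@H]2C(C)(C)C(=O)CC[C@@]2(C)[C@@H]1CO[Si](c1ccccc1)(c1ccccc1)C(C)(C)C | intermediate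
17 | (4R,4aS,8aS)-4-{[tert-butyl(diphenyl)silyl]oxymethyl}-3,4a,8,8-tetramethyl-4a,5,6,8a-tetrahydronaphthalene-1,7(4H,8H)-dione (trans-fused 3,6-dioxo-7-ene, C11 silyl ether; key-step product) | CC1=CC(=O)[C@@H]2C(C)(C)C(=O)CC[C@@]2(C)[C@@H]1CO[Si](c1ccccc1)(c1ccccc1)C(C)(C)C | intermediate
18 | (1S,4R,4aS,7S,8aS)-4-{[tert-butyl(diphenyl)silyl]oxymethyl}-3,4a,8,8-tetramethyl-1,4,4a,5,6,7,8,8a-octahydronaphthalene-1,7-diol (axial C3 alcohol; C6 alcohol on the face of the C10 methyl) | CC1=C[C@H](O)[C@@H]2C(C)(C)[C@@H](O)CC[C@@]2(C)[C@@H]1CO[Si](c1ccccc1)(c1ccccc1)C(C)(C)C | intermediate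
19 | (1S,4R,4aS,7S,8aS)-4-(hydroxymethyl)-3,4a,8,8-tetramethyl-1,4,4a,5,6,7,8,8a-octahydronaphthalene-1,7-diol | CC1=C[C@H](O)[C@@H]2C(C)(C)[C@@H](O)CC[C@@]2(C)[C@@H]1CO | intermediate
20 | umbelliferone (7-hydroxy-2H-chromen-2-one) | O=c1ccc2ccc(O)cc2o1 | starting material
21 | 7-{[(1R,4S,4aS,6S,8aS)-4,6-dihydroxy-2,5,5,8a-tetramethyl-1,4,4a,5,6,7,8,8a-octahydronaphthalen-1-yl]methoxy}-2H-chromen-2-one | CC1=C[C@H](O)[C@@H]2C(C)(C)[C@@H](O)CC[C@@]2(C)[C@@H]1COc1ccc2ccc(=O)oc2c1 | intermediate
22 | ferocaulidin, 7-{[(1R,4aS,6S,8aS)-6-hydroxy-2,5,5,8a-tetramethyl-4-oxo-1,4,4a,5,6,7,8,8a-octahydronaphthalen-1-yl]methoxy}-2H-chromen-2-one | CC1=CC(=O)[C@@H]2C(C)(C)[C@@H](O)CC[C@@]2(C)[C@@H]1COc1ccc2ccc(=O)oc2c1 | target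

Total step count: 15
Longest linear sequence: 15 steps (1 to 22)

Steps most likely to fail

Step 11. The radical cation or the oxocarbenium ion may be intercepted by nitrate or lose silicon before the hindered C4–C5 bond forms, which would return uncyclised diketone or α-oxygenated ketones. The fallback forms the same bond by an atom-transfer radical cyclisation instead of a two-electron oxidation. It sets out from 15, which would be treated with N-bromosuccinimide (THF, −78 °C); the more reactive trimethylsilyl dienol ether should be brominated at C5 to give the 5-bromo enone that still carries the chain triethylsilyl enol ether F1. Et3B with a trace of air (benzene, 23 °C) would then start a bromine-atom-transfer chain: the C5 α-keto radical adds to C4 of the enol ether in the 6-endo mode, the α-silyloxy radical at C3 abstracts bromine, and the α-bromo silyl ether collapses to the C3 ketone. Radical addition of α-bromo ketones to silyl enol ethers to give 1,4-diketones is a known reaction type. After equilibration at C5 with K2CO3 in MeOH the sequence comes back to the route at 17.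

Step 2. Conjugate addition to the hindered β,β-disubstituted enone may be slow, the Lewis acid may attack the trisubstituted alkene on long heating, and nothing in the substrate differentiates the two faces at C9. The fallback assembles the same Michael adduct stepwise with a doubly activated acceptor. It sets out from 3, which would be condensed with commercial 6-methylhept-5-en-2-one (CC(C)=CCCC(C)=O) under Knoevenagel conditions (TiCl4, pyridine, THF, 0 → 23 °C) to give methyl 2-acetyl-3,7-dimethylocta-2,6-dienoate F2. Mukaiyama–Michael addition of 2-(trimethylsilyloxy)propene (TiCl4, CH2Cl2, −78 °C) would give 4, and aldol condensation (pyrrolidine, AcOH, toluene, reflux) would close the ring. The sequence comes back to the route at 5, with the same separation and recycling of the C9 epimers.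

Step 5. Enzymatic discrimination may be too weak, because the stereocentre lies β to the reacting carbinol and is flanked by a quaternary carbon. The fallback is a covalent resolution. It sets out from 7, which would be esterified with (S)-O-acetylmandelic acid (N,N′-dicyclohexylcarbodiimide, catalytic 4-(dimethylamino)pyridine, CH2Cl2, 0 °C) to give two diastereomeric esters. These would be separated by chromatography or crystallisation, and the ester of the (4S,5R)-alcohol, {(1S,6R)-2,6-dimethyl-6-(4-methylpent-3-en-1-yl)-4-oxocyclohex-2-en-1-yl}methyl (2S)-2-(acetyloxy)-2-phenylacetate F3, would be methanolysed (K2CO3, MeOH, 0 °C). The sequence comes back to the route at 8.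

Further compounds
F1 | step 11 | 5-bromo derivative of the ring enone bearing the C11 tert-butyldiphenylsilyl ether and the chain C3=C4 triethylsilyl enol ether (C9 and C10 as in 15; both C5 epimers) | CC1=CC(=O)C(Br)[C@@](C)(CCC(O[Si](CC)(CC)CC)=C(C)C)[C@@H]1CO[Si](c1ccccc1)(c1ccccc1)C(C)(C)C
F2 | step 2 | methyl 2-acetyl-3,7-dimethylocta-2,6-dienoate (E/Z mixture) | CC(=O)C(C(=O)OC)=C(C)CCC=C(C)C
F3 | step 5 | {(1S,6R)-2,6-dimethyl-6-(4-methylpent-3-en-1-yl)-4-oxocyclohex-2-en-1-yl}methyl (2S)-2-(acetyloxy)-2-phenylacetate | CC1=CC(=O)C[C@@](C)(CCC=C(C)C)[C@@H]1COC(=O)[C@@H](OC(C)=O)c1ccccc1
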